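At late times a flask of this kind should hold its reacted monomer in about as many chains as it had initiator, so the length heads for monomer over initiator: 100 units at the 1 mol% loading of both recipes.

in all of them: protic impurity 0.0210 M; initiator 1 mol%; time 2.5 h
- zeta: free monomer 0.21 M
- gamma: free monomer 0.10 M

1. which of the two ends with the longer chains by the average number of monomer units in a chain (chains begun, living or dead) ("neither" if they lie within 10%) (zeta / gamma / neither)
2. average number of monomer units in a chain (chains begun, living or dead) at the end, zeta
3. average number of monomer units in a chain (chains begun, living or dead) at the end, gamma

Since both recipes head for that same length, a gap at 2.5 h has to come from the clock. The crossing to look for is where time stops setting the length and the charge ratio takes over.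

Not every number needs the same care. The initiator's own decay, at 0.12 /h, is slower than the starting of chains, at 1.16 /h in zeta and 0.550 /h in gamma, so an error there moves the number of chains by some part of those shares, 0.104 in zeta and 0.218 in gamma. The protic impurity is charged at 10.0% of zeta's free monomer and 21.0% of gamma's, so an error in its rate constant shifts free monomer by some part of that. A wrong loading moves the late length, and through the number of living ends it also moves how fast free monomer thins. An error in the growth constant, the monomer charge or the time passes straight into the length.

Those three multiply. A chain begun at the outset, with free monomer held at its charge, adds 115 units in zeta; this growth allowance is 55.0 in gamma. Chains begin through the run and free monomer thins, so this reckoning by hand takes 0.5 of the allowance: 57.5 units for zeta and 27.5 for gamma, both short of 100, with time still in control.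

The forecast names zeta, with 58 for zeta and 29 for gamma, against 27.5 by hand for gamma, and concludes that “zeta's chains are about twice as long”.

The simulation gives zeta, with 57.9 for zeta and 29.6 for gamma. Left until 25.0 h, they read 105 and 103.

    free monomer + initiator → living end + monomer in chains (k1 = 5.5 /M/h)
    free monomer + living end → monomer in chains + living end, rate k2*[living end]*[free monomer] (k2 = 220 /M/h)
    protic impurity + free monomer → quenched substrate (k3 = 4.8 /M/h)
    initiator → spent initiator (k4 = 0.12 /h)

Zeta's length is 0.503 of its allowance and gamma's 0.538 of its own. At 2.50 h, free monomer still stands at 44.9% of charge in zeta and 68.4% in gamma, so both readings are taken with chains still growing. The flask gamma left until 6.0 h has an allowance of 132, which gives 66.0 units by the same share. It reads 61.5, or 0.466 of that allowance, with 36.7% of its free monomer left.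

The constants used here stand for no real mixture; no experiment stands behind them.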